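**Retrosynthetic overview**
Kanzonol X ⇐ global MOM removal ⇐ one double directed ortho-metalation/prenylation at C8 and C3′ of the (R)-tris-MOM isoflavan; the prenyl groups come last so that no other alkene meets the carbene or the hydrogenation.
The (R) centre at C3 ⇐ iridium-catalysed asymmetric hydrogenation of the C3=C4 bond of an isoflav-3-ene (3-aryl-2H-chromene).
Pyran ring C ⇐ furan ring of 6-(methoxymethoxy)benzofuran by one-carbon ring expansion: the ring-B aryl chlorocarbene puts its carbon between C2 and C3 of the benzofuran (cyclopropanation, opening to the isoflavylium ion, hydride capture at C2).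
Enabling feature: C3 of ring C is a CH(aryl) carbon flanked by C2 (on O1) and C4 (on C4a); deleting it leaves the enol-ether C2=C3 bond of a benzofuran, and the O1 lone pair turns the ring-opened C2–C3–C4 cation into an aromatic benzopyrylium.
Ring order: rings A and B are bought (benzofuran-6-ol, 2,4-dihydroxybenzonitrile); ring C is formed in step 5 from the five-membered furan ring.

Key step: step 5

Assumption: C3 of the target is R by the CIP rules; isoflavonoid numbering is used (O1, C2, C3, C4, C4a–C8a, ring B primed), and benzofuran-6-ol and 2,4-dihydroxybenzonitrile are taken as commercially available.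

**Route**

Step 1
Reactants: 1 benzofuran-6-ol
Product: 2 6-(methoxymethoxy)-1-benzofuran
Conditions: NaH, MOMCl, DMF, 0 °C to rt
Reagents that add atoms: chloromethyl methyl ether (MOMCl), COCCl
Why: Williamson-type O-alkylation of the sodium phenoxide installs the MOM acetal that later directs lithiation to C8.

Step 2
Reactants: 3 2,4-dihydroxybenzonitrile
Product: 4 2,4-bis(methoxymethoxy)benzonitrile
Conditions: NaH (2.4 equiv), MOMCl (2.4 equiv), DMF, 0 °C to rt
Reagents that add atoms: chloromethyl methyl ether (MOMCl), COCCl
Why: Double Williamson-type O-alkylation of the bis-phenoxide gives the two MOM acetals that later direct lithiation to C3′.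

Step 3
Reactants: 4 2,4-bis(methoxymethoxy)benzonitrile
Product: 6 2,4-bis(methoxymethoxy)benzamidinium chloride, via lithium N,N′-bis(trimethylsilyl)amidinate 5 (not isolated)
Conditions: LiN(SiMe3)2 (1.2 equiv), THF, 0 °C to rt; then HCl (2.0 equiv, 1.25 M in EtOH), 0 °C
Reagents that add atoms: lithium bis(trimethylsilyl)amide, [Li]N([Si](C)(C)C)[Si](C)(C)C; hydrogen chloride, Cl
Why: Addition of the silylamide to the nitrile and N-desilylation is the standard route to aryl amidinium salts, and the two equivalents of cold ethanolic HCl are consumed by the amidinate so that the MOM acetals should not meet free acid.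

Step 4
Reactants: 6 2,4-bis(methoxymethoxy)benzamidinium chloride
Product: 7 3-chloro-3-[2,4-bis(methoxymethoxy)phenyl]-3H-diazirine
Conditions: NaOCl (aq.), DMSO/pentane, 0 °C; kept cold and used at once as a pentane solution
Reagents that add atoms: sodium hypochlorite, [Na+].[O-]Cl
Why: Graham oxidation of an amidinium salt (N-chlorination, N–N closure, return of chloride to carbon) is the standard preparation of 3-aryl-3-chlorodiazirines, and the amidinium group should deactivate the resorcinol ring against ring chlorination.

Step 5
Reactants: 2 6-(methoxymethoxy)-1-benzofuran; 7 3-chloro-3-[2,4-bis(methoxymethoxy)phenyl]-3H-diazirine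
Product: 10 7-(methoxymethoxy)-3-[2,4-bis(methoxymethoxy)phenyl]-2H-chromene, via chlorocyclopropane adduct 8 (not isolated), via isoflavylium chloride 9 (not isolated)
Conditions: 2 (3 equiv), 4 Å MS, MeCN, slow addition of 7, 35 °C, dark; then NaBH4 (solid, 2 equiv), −20 °C to 0 °C
Reagents that add atoms: none
Why: Proposed new method: thermal loss of N2 from 7 should give a singlet arylchlorocarbene that adds [2+1] to the electron-rich enol-ether C2=C3 bond of 2 to give cyclopropane 8, whose C–Cl bond ionises with disrotatory opening of the ring-fusion bond, so that the five-membered furan ring becomes the six-membered aromatic benzopyrylium ring of 9, and borohydride then adds at C2 to give the 2H-chromene 10. The closest known reaction types are the dihalocarbene ring expansion of benzofurans to 3-halo-2H-chromenes and the chlorodiazirine carbon-atom insertion into indoles (Ciamician–Dennstedt type), together with the borohydride reduction of isoflavylium salts to isoflav-3-enes. The three-membered ring closes by concerted cheletropic addition, and the pyran ring is not closed by a cyclisation but arises by electrocyclic cleavage of the bond shared by the three- and five-membered rings. The stereocentres of 8 are erased on ionisation, so both C1 epimers and both enantiomers converge on one planar cation and 10 is achiral; the 2,4-dioxygenated aryl group should allow ionisation from either epimer. The step needs the carbene to prefer C2=C3 over insertion into the ortho OCH2O group, which the high concentration of the enol-ether π bond and the absence of any other alkene (no prenyl group is yet present) should secure, and it needs hydride attack at C2 rather than C4, which the higher positive charge next to the oxonium oxygen and the conjugated stilbene-type product should favour.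

Step 6
Reactants: 10 7-(methoxymethoxy)-3-[2,4-bis(methoxymethoxy)phenyl]-2H-chromene
Product: 11 (3R)-7-(methoxymethoxy)-3-[2,4-bis(methoxymethoxy)phenyl]-3,4-dihydro-2H-chromene
Conditions: H2 (50 bar), [Ir(cod)(L)]BArF (2 mol %; cod = 1,5-cyclooctadiene, L = (4S,5S)-ThrePHOX phosphinite–oxazoline, BArF = B[3,5-(CF3)2C6H3]4), CH2Cl2, rt
Reagents that add atoms: none
Why: Asymmetric hydrogenation of the trisubstituted C3=C4 bond of 3-aryl-2H-chromenes with iridium P,N-ligand catalysts has close precedent, the chiral ligand controls the face of hydrogen delivery to C3 and so sets the (R) centre, and the (4S,5S) ligand is proposed by analogy with 4′-substituted isoflavenes, its antipode being used if the sense of induction proves opposite.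

Step 7
Reactants: 11 (3R)-7-(methoxymethoxy)-3-[2,4-bis(methoxymethoxy)phenyl]-3,4-dihydro-2H-chromene
Product: 13 (3R)-7-(methoxymethoxy)-3-[2,4-bis(methoxymethoxy)-3-(3-methylbut-2-en-1-yl)phenyl]-8-(3-methylbut-2-en-1-yl)-3,4-dihydro-2H-chromene, via 8,3′-dilithio isoflavan 12 (not isolated)
Conditions: n-BuLi (3 equiv), TMEDA, THF, −20 °C to 0 °C; then CuBr·SMe2 (20 mol %), prenyl bromide (4 equiv), −78 °C to rt
Reagents that add atoms: 1-bromo-3-methylbut-2-ene (prenyl bromide), CC(C)=CCBr
Why: Directed ortho-metalation should lithiate C8 (between O1 and the 7-OMOM group) and C3′ (between the 2′- and 4′-OMOM groups), each the only ring carbon flanked by two oxygen substituents, and copper-catalysed SN2 allylation then installs both prenyl groups while the non-acidic C3–H is untouched.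

Step 8
Reactants: 13 (3R)-7-(methoxymethoxy)-3-[2,4-bis(methoxymethoxy)-3-(3-methylbut-2-en-1-yl)phenyl]-8-(3-methylbut-2-en-1-yl)-3,4-dihydro-2H-chromene
Product: 14 Kanzonol X
Conditions: aq. HCl (3 M, 0.5 equiv), MeOH, 40 °C
Reagents that add atoms: none
Why: Acid-catalysed acetal exchange with methanol removes the three MOM groups, and dilute acid at mild temperature is chosen so that the ortho-prenylphenols should not cyclise to dimethylchromans and C3, which has no epimerisation pathway, stays (R).

**Compound list**
1 | benzofuran-6-ol | Oc1ccc2ccoc2c1 | starting material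
2 | 6-(methoxymethoxy)-1-benzofuran | COCOc1ccc2ccoc2c1 | intermediate
3 | 2,4-dihydroxybenzonitrile | N#Cc1ccc(O)cc1O | starting material
4 | 2,4-bis(methoxymethoxy)benzonitrile | N#Cc1ccc(OCOC)cc1OCOC | intermediate
5 | lithium N,N′-bis(trimethylsilyl)-2,4-bis(methoxymethoxy)benzamidinate (not isolated) | COCOc1ccc(C(=N[Si](C)(C)C)N([Li])[Si](C)(C)C)c(OCOC)c1 | intermediate
6 | 2,4-bis(methoxymethoxy)benzamidinium chloride | COCOc1ccc(C(N)=[NH2+])c(OCOC)c1.[Cl-] | intermediate
7 | 3-chloro-3-[2,4-bis(methoxymethoxy)phenyl]-3H-diazirine | COCOc1ccc(C2(Cl)N=N2)c(OCOC)c1 | intermediate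
8 | 1-chloro-1-[2,4-bis(methoxymethoxy)phenyl]-4-(methoxymethoxy)-1a,6b-dihydro-1H-cyclopropa[b][1]benzofuran (cis-fused, mixture of C1 epimers, racemic; not isolated) | COCOc1ccc(C2(Cl)C3Oc4cc(OCOC)ccc4C23)c(OCOC)c1 | intermediate
9 | 7-(methoxymethoxy)-3-[2,4-bis(methoxymethoxy)phenyl]chromenylium chloride (isoflavylium chloride; not isolated) | COCOc1ccc(-c2cc3ccc(OCOC)cc3[o+]c2)c(OCOC)c1.[Cl-] | intermediate
10 | 7-(methoxymethoxy)-3-[2,4-bis(methoxymethoxy)phenyl]-2H-chromene | COCOc1ccc(C2=Cc3ccc(OCOC)cc3OC2)c(OCOC)c1 | intermediate
11 | (3R)-7-(methoxymethoxy)-3-[2,4-bis(methoxymethoxy)phenyl]-3,4-dihydro-2H-chromene | COCOc1ccc([C@@H]2COc3cc(OCOC)ccc3C2)c(OCOC)c1 | intermediate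
12 | (3R)-8-lithio-3-[3-lithio-2,4-bis(methoxymethoxy)phenyl]-7-(methoxymethoxy)-3,4-dihydro-2H-chromene (not isolated) | COCOc1ccc([C@@H]2COc3c([Li])c(OCOC)ccc3C2)c(OCOC)c1[Li] | intermediate
13 | (3R)-7-(methoxymethoxy)-3-[2,4-bis(methoxymethoxy)-3-(3-methylbut-2-en-1-yl)phenyl]-8-(3-methylbut-2-en-1-yl)-3,4-dihydro-2H-chromene | COCOc1ccc([C@@H]2COc3c(CC=C(C)C)c(OCOC)ccc3C2)c(OCOC)c1CC=C(C)C | intermediate
14 | Kanzonol X, 4-[(3R)-7-hydroxy-8-(3-methylbut-2-en-1-yl)-3,4-dihydro-2H-chromen-3-yl]-2-(3-methylbut-2-en-1-yl)benzene-1,3-diol | CC(C)=CCc1c(O)ccc([C@@H]2COc3c(ccc(O)c3CC=C(C)C)C2)c1O | target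

**Totals and risks**
Total step count: 8. Longest linear sequence: 7 steps (3 → 4 → 6 → 7 → 10 → 11 → 13 → 14; step 1 is the side branch).

Steps most likely to fail:

Step 5 (proposed new method). The carbene may be lost to insertion into the neighbouring OCH2O group, to azine formation or to premature decomposition of the electron-rich diazirine, whose preparation in step 4 may also suffer ring chlorination; hydride may add at C4 as well as at C2. The fallback uses known chemistry, keeps the one-carbon ring expansion of the furan ring and brings in ring B by cross-coupling. It sets out from compound 2, which with CHBr3 and KOt-Bu in hexane at 0 °C should give the dibromocarbene adduct 1,1-dibromo-4-(methoxymethoxy)-1a,6b-dihydro-1H-cyclopropa[b][1]benzofuran F1. Heating F1 with K2CO3 in EtOH should open it to 3-bromo-2-ethoxy-7-(methoxymethoxy)-2H-chromene F2. In parallel, commercially available 4-bromoresorcinol is converted with NaH and MOMCl into 1-bromo-2,4-bis(methoxymethoxy)benzene F3, and by Miyaura borylation (bis(pinacolato)diboron, PdCl2(dppf), KOAc, dioxane, 90 °C) into 2-[2,4-bis(methoxymethoxy)phenyl]-4,4,5,5-tetramethyl-1,3,2-dioxaborolane F4. Suzuki–Miyaura coupling of F2 with F4 (Pd(PPh3)4, K3PO4, dioxane/H2O, 80 °C) should give 2-ethoxy-7-(methoxymethoxy)-3-[2,4-bis(methoxymethoxy)phenyl]-2H-chromene F5. With Me3SiCl in MeCN at −20 °C, F5 should ionise to the isoflavylium chloride, so the fallback comes back to the route at compound 9, which is reduced with NaBH4 to 10 as in step 5.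

Step 7. The second lithiation may stay incomplete, and the allylation may suffer SN2′ attack (reverse prenyl), halogen–metal exchange or proton quench by elimination from prenyl bromide. The fallback replaces the allylic substitution by cross-coupling. It sets out from compound 11, lithiated as in step 7 to the dilithio species 12, which is quenched with I2 at −78 °C to give (3R)-8-iodo-3-[3-iodo-2,4-bis(methoxymethoxy)phenyl]-7-(methoxymethoxy)-3,4-dihydro-2H-chromene F6. Iodine is the most dependable trap for an aryllithium, and any mono-iodide can be separated and resubmitted. A double Stille coupling of F6 with tributyl(3-methylbut-2-en-1-yl)stannane (Pd(PPh3)4, DMF, 90 °C) should then bring the fallback back to the route at compound 13.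

Step 6. Facial discrimination may be poor with the ortho-substituted aryl group, the hindered alkene may hydrogenate slowly, or the acidic iridium hydride may remove a MOM group. The fallback sets the centre by a dynamic kinetic resolution instead. It sets out from compound 10; hydroboration with BH3·THF should give the C4 alkylborane, (3,4-trans)-4-boranyl-7-(methoxymethoxy)-3-[2,4-bis(methoxymethoxy)phenyl]chroman F7. Oxidation in the same flask (NaOH, H2O2) should give racemic trans-7-(methoxymethoxy)-3-[2,4-bis(methoxymethoxy)phenyl]chroman-4-ol F8. Dess–Martin oxidation should give the racemic isoflavanone 7-(methoxymethoxy)-3-[2,4-bis(methoxymethoxy)phenyl]chroman-4-one F9, whose C3 epimerises through the enol. Noyori-type transfer hydrogenation (RuCl(p-cymene)[(R,R)-TsDPEN], HCO2H/Et3N, rt) is expected to funnel both enantiomers of F9 into (3R,4R)-cis-7-(methoxymethoxy)-3-[2,4-bis(methoxymethoxy)phenyl]chroman-4-ol F10. Hydrogenolysis of the benzylic C4–O bond (H2, Pd(OH)2/C, EtOAc with a trace of AcOH) should bring the fallback back to the route at compound 11.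

**Further compounds**
F1 | step 5 | 1,1-dibromo-4-(methoxymethoxy)-1a,6b-dihydro-1H-cyclopropa[b][1]benzofuran (racemic) | COCOc1ccc2c(c1)OC1C2C1(Br)Br
F2 | step 5 | 3-bromo-2-ethoxy-7-(methoxymethoxy)-2H-chromene (racemic) | CCOC1Oc2cc(OCOC)ccc2C=C1Br
F3 | step 5 | 1-bromo-2,4-bis(methoxymethoxy)benzene | COCOc1ccc(Br)c(OCOC)c1
F4 | step 5 | 2-[2,4-bis(methoxymethoxy)phenyl]-4,4,5,5-tetramethyl-1,3,2-dioxaborolane | COCOc1ccc(B2OC(C)(C)C(C)(C)O2)c(OCOC)c1
F5 | step 5 | 2-ethoxy-7-(methoxymethoxy)-3-[2,4-bis(methoxymethoxy)phenyl]-2H-chromene (racemic) | CCOC1Oc2cc(OCOC)ccc2C=C1c1ccc(OCOC)cc1OCOC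
F6 | step 7 | (3R)-8-iodo-3-[3-iodo-2,4-bis(methoxymethoxy)phenyl]-7-(methoxymethoxy)-3,4-dihydro-2H-chromene | COCOc1ccc([C@@H]2COc3c(I)c(OCOC)ccc3C2)c(OCOC)c1I
F7 | step 6 | (3,4-trans)-4-boranyl-7-(methoxymethoxy)-3-[2,4-bis(methoxymethoxy)phenyl]chroman (racemic, one enantiomer drawn) | COCOc1ccc([C@@H]2COc3cc(OCOC)ccc3[C@H]2B)c(OCOC)c1
F8 | step 6 | trans-(3R*,4S*)-7-(methoxymethoxy)-3-[2,4-bis(methoxymethoxy)phenyl]chroman-4-ol (racemic, one enantiomer drawn) | COCOc1ccc([C@@H]2COc3cc(OCOC)ccc3[C@H]2O)c(OCOC)c1
F9 | step 6 | 7-(methoxymethoxy)-3-[2,4-bis(methoxymethoxy)phenyl]chroman-4-one (racemic) | COCOc1ccc(C2COc3cc(OCOC)ccc3C2=O)c(OCOC)c1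
F10 | step 6 | (3R,4R)-cis-7-(methoxymethoxy)-3-[2,4-bis(methoxymethoxy)phenyl]chroman-4-ol | COCOc1ccc([C@@H]2COc3cc(OCOC)ccc3[C@@H]2O)c(OCOC)c1
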